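**Plan**

- Arenes are lettered A (benzyl guaiacol), B, C, D (arenes of dihydrobenzofuran units 1, 2, 3, counted from the tetrahydrofuran) and E (terminal guaiacol). The retrosynthesis cuts, in order: the tetrahydrofuran O1–C2 bond (ether closure) and C2–C3 bond (aldol), giving a ring B aldehyde and an (S)-benzyl lactone carrying ring A; the C2–C3 bonds of units 1 and 2 together; the two ArO–CH2 ether bonds; C2–C3 of unit 3.
- Enabling feature: in units 1 and 2, C3 sits on the ring B (or ring C) carbon ortho to the ring oxygen, and that oxygen carries the benzylic C2. Both units are (2S,3R), so both C2–C3 bonds can be made at once by carbene insertion into ArO–CH2–Ar under one chiral catalyst.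
- Forward: one phenolic arylacetate block from 5-bromovanillin serves rings B, C and D. Unit 3 is closed first (single insertion, mirror-image catalyst), rings C and B are attached by two Mitsunobu etherifications, units 1 and 2 close together, and the tetrahydrofuran closes last after a lactone aldol.
- Stereochemistry: C2 of each dihydrobenzofuran comes from the chiral dirhodium catalyst and C3 from base equilibration to trans. Tetrahydrofuran C4 comes from an Evans alkylation, C3 from the trans-selective lactone aldol, and C2 from a stereoconvergent benzylic cation closure.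

Key step: step 19

Assumption: Rh2(S-PTTL)4 is taken to give the 2R dihydrobenzofuran and Rh2(R-PTTL)4 the 2S one, by analogy with simpler 2-benzyloxyphenyl diazoacetates; if these substrates respond in the opposite sense, the two catalysts are exchanged between steps 11 and 19.

Shorthand:
- TIPS = triisopropylsilyl; TBS = tert-butyldimethylsilyl.
- ArSi = 3-methoxy-4-(triisopropylsilyloxy)phenyl (protected ring A or ring E).
- DE = (2R,3S)-2-ArSi-7-methoxy-3-[(triisopropylsilyloxy)methyl]-2,3-dihydro-1-benzofuran-5-yl (unit 3 on ring D).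
- BCDE = (2S,3R)-3-[(tert-butyldimethylsilyloxy)methyl]-2-{(2S,3R)-3-[(tert-butyldimethylsilyloxy)methyl]-2-DE-7-methoxy-2,3-dihydro-1-benzofuran-5-yl}-7-methoxy-2,3-dihydro-1-benzofuran-5-yl.
- Rh2(S-PTTL)4 = dirhodium tetrakis[N-phthaloyl-(S)-tert-leucinate]; Rh2(R-PTTL)4 is its mirror image.
- p-ABSA = 4-acetamidobenzenesulfonyl azide.

**Route**

Step 1
Reactants: 1 5-bromovanillin
Product: 2 4-(benzyloxy)-3-bromo-5-methoxybenzaldehyde
Conditions: BnBr, K2CO3, DMF, rt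
Reagents that add atoms: benzyl bromide, BrCc1ccccc1
Why: Williamson etherification of the phenoxide masks the phenol, which would otherwise divert the later palladium arylation towards a benzofuranone.

Step 2
Reactants: 2 4-(benzyloxy)-3-bromo-5-methoxybenzaldehyde
Product: 3 2-[4-(benzyloxy)-3-bromo-5-methoxyphenyl]-1,3-dioxolane
Conditions: ethylene glycol, TsOH·H2O (cat.), toluene, reflux, Dean–Stark
Reagents that add atoms: ethylene glycol, OCCO
Why: Acid-catalysed acetalisation with azeotropic removal of water protects the aldehyde from Knoevenagel condensation with the malonate and from the later base, hydride and carbene steps on rings B and D.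

Step 3
Reactants: 3 2-[4-(benzyloxy)-3-bromo-5-methoxyphenyl]-1,3-dioxolane; 4 dimethyl malonate
Product: 5 dimethyl 2-[2-(benzyloxy)-5-(1,3-dioxolan-2-yl)-3-methoxyphenyl]malonate
Conditions: Pd(OAc)2 (2 mol%), P(t-Bu)3·HBF4 (4 mol%), K3PO4, toluene, 90 °C
Reagents that add atoms: none
Why: Palladium-catalysed α-arylation of a malonate enolate with a bulky electron-rich phosphine is reliable for ortho-alkoxy aryl bromides, and the acetal and benzyl ether are inert to it.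

Step 4
Reactants: 5 dimethyl 2-[2-(benzyloxy)-5-(1,3-dioxolan-2-yl)-3-methoxyphenyl]malonate
Product: 6 methyl 2-[2-(benzyloxy)-5-(1,3-dioxolan-2-yl)-3-methoxyphenyl]acetate
Conditions: LiCl, H2O, DMSO, 140 °C
Reagents that add atoms: none
Why: Krapcho dealkoxycarbonylation removes one ester group of the aryl malonate under neutral conditions that leave the dioxolane and the benzyl ether intact.

Step 5
Reactants: 6 methyl 2-[2-(benzyloxy)-5-(1,3-dioxolan-2-yl)-3-methoxyphenyl]acetate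
Product: 7 methyl 2-[5-(1,3-dioxolan-2-yl)-2-hydroxy-3-methoxyphenyl]acetate
Conditions: H2 (1 atm), 10% Pd/C, EtOAc, rt
Reagents that add atoms: none
Why: Hydrogenolysis cleaves the aryl benzyl ether quickly, while the dioxolane is stable in neutral ethyl acetate and the methyl ester is untouched.

Step 6
Reactants: 7 methyl 2-[5-(1,3-dioxolan-2-yl)-2-hydroxy-3-methoxyphenyl]acetate (the portion destined for ring C)
Product: 8 methyl 2-(5-formyl-2-hydroxy-3-methoxyphenyl)acetate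
Conditions: PPTS (cat.), acetone/H2O (10:1), 40 °C
Reagents that add atoms: water, O
Why: Mild acid-catalysed acetal hydrolysis frees the electron-rich aldehyde without lactonising the ortho-hydroxyphenylacetate.

Step 7
Reactants: 9 vanillin
Product: 10 3-methoxy-4-(triisopropylsilyloxy)benzaldehyde
Conditions: TIPSCl, imidazole, DMF, rt
Reagents that add atoms: triisopropylsilyl chloride, CC(C)[Si](Cl)(C(C)C)C(C)C
Why: Silylation of the phenol gives an aryl silyl ether that should withstand DBU, hydride and mild acid in the later steps and is removed by fluoride at the end.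

Step 8
Reactants: 10 3-methoxy-4-(triisopropylsilyloxy)benzaldehyde
Product: 11 [3-methoxy-4-(triisopropylsilyloxy)phenyl]methanol
Conditions: NaBH4, MeOH, 0 °C
Reagents that add atoms: none
Why: Borohydride reduction of the aldehyde gives the benzylic alcohol needed as the Mitsunobu partner.

Step 9
Reactants: 7 methyl 2-[5-(1,3-dioxolan-2-yl)-2-hydroxy-3-methoxyphenyl]acetate; 11 [3-methoxy-4-(triisopropylsilyloxy)phenyl]methanol
Product: 12 methyl 2-[2-(ArSi-methoxy)-5-(1,3-dioxolan-2-yl)-3-methoxyphenyl]acetate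
Conditions: PPh3, DIAD, THF, 0 °C to rt
Reagents that add atoms: none
Why: Mitsunobu etherification joins the phenol to the electron-rich benzylic alcohol under neutral conditions that spare the aryl silyl ether and the acetal.

Step 10
Reactants: 12 methyl 2-[2-(ArSi-methoxy)-5-(1,3-dioxolan-2-yl)-3-methoxyphenyl]acetate
Product: 13 methyl 2-[2-(ArSi-methoxy)-5-(1,3-dioxolan-2-yl)-3-methoxyphenyl]-2-diazoacetate
Conditions: p-ABSA, DBU, MeCN, 0 °C to rt
Reagents that add atoms: 4-acetamidobenzenesulfonyl azide, CC(=O)Nc1ccc(cc1)S(=O)(=O)N=[N+]=[N-]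
Why: Regitz diazo transfer to the DBU-generated arylacetate enolate gives the donor–acceptor diazo ester.

Step 11
Reactants: 13 methyl 2-[2-(ArSi-methoxy)-5-(1,3-dioxolan-2-yl)-3-methoxyphenyl]-2-diazoacetate
Product: 15 methyl (2R,3R)-2-ArSi-5-(1,3-dioxolan-2-yl)-7-methoxy-2,3-dihydro-1-benzofuran-3-carboxylate (trans), via cis ester 14 (not isolated)
Conditions: Rh2(S-PTTL)4 (2 mol%), toluene, −78 °C; then DBU, −78 to 40 °C
Reagents that add atoms: none
Why: Enantioselective intramolecular 1,5 C–H insertion of the dirhodium carbene into the ArO–CH2–Ar bond should give the cis dihydrobenzofuran with C2 set as R by the catalyst, and DBU then epimerises the ester-bearing C3 to the more stable trans isomer.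

Step 12
Reactants: 15 methyl (2R,3R)-2-ArSi-5-(1,3-dioxolan-2-yl)-7-methoxy-2,3-dihydro-1-benzofuran-3-carboxylate
Product: 17 (2R,3S)-2-ArSi-3-(hydroxymethyl)-7-methoxy-2,3-dihydro-1-benzofuran-5-carbaldehyde, via acetal alcohol 16 (not isolated)
Conditions: LiAlH4, THF, 0 °C; then aq HCl (1 mol/L), THF, rt
Reagents that add atoms: water, O
Why: Hydride reduction turns the ester into the primary alcohol, which removes the acidic C3–H before the later base steps, and the acidic work-up hydrolyses the dioxolane without touching C2, C3 or the aryl silyl ether.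

Step 13
Reactants: 17 (2R,3S)-2-ArSi-3-(hydroxymethyl)-7-methoxy-2,3-dihydro-1-benzofuran-5-carbaldehyde
Product: 18 (2R,3S)-2-ArSi-7-methoxy-3-[(triisopropylsilyloxy)methyl]-2,3-dihydro-1-benzofuran-5-carbaldehyde
Conditions: TIPSCl, imidazole, DMF, rt
Reagents that add atoms: triisopropylsilyl chloride, CC(C)[Si](Cl)(C(C)C)C(C)C
Why: Silylation of the primary alcohol gives an ether that should survive the Mitsunobu, diazo-transfer, carbene, hydride and dilute-acid steps ahead.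

Step 14
Reactants: 18 (2R,3S)-2-ArSi-7-methoxy-3-[(triisopropylsilyloxy)methyl]-2,3-dihydro-1-benzofuran-5-carbaldehyde
Product: 19 DE-methanol
Conditions: NaBH4, MeOH/THF, 0 °C
Reagents that add atoms: none
Why: Borohydride reduction of the aldehyde gives the ring D benzylic alcohol for coupling to ring C.

Step 15
Reactants: 8 methyl 2-(5-formyl-2-hydroxy-3-methoxyphenyl)acetate; 19 DE-methanol
Product: 20 methyl 2-[2-(DE-methoxy)-5-formyl-3-methoxyphenyl]acetate
Conditions: PPh3, DIAD, THF, 0 °C to rt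
Reagents that add atoms: none
Why: Mitsunobu etherification joins the phenol, made more acidic by its para-formyl group, to the para-alkoxybenzylic alcohol under neutral conditions that leave the aldehyde, ester and silyl ethers untouched.

Step 16
Reactants: 20 methyl 2-[2-(DE-methoxy)-5-formyl-3-methoxyphenyl]acetate
Product: 21 methyl 2-[2-(DE-methoxy)-5-(hydroxymethyl)-3-methoxyphenyl]acetate
Conditions: NaBH4, MeOH/THF, 0 °C
Reagents that add atoms: none
Why: Borohydride reduces the aryl aldehyde chemoselectively in the presence of the methyl ester and gives the benzylic alcohol for the second fragment coupling.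

Step 17
Reactants: 7 methyl 2-[5-(1,3-dioxolan-2-yl)-2-hydroxy-3-methoxyphenyl]acetate; 21 methyl 2-[2-(DE-methoxy)-5-(hydroxymethyl)-3-methoxyphenyl]acetate
Product: 22 methyl 2-[2-{[4-(DE-methoxy)-3-methoxy-5-(2-methoxy-2-oxoethyl)phenyl]methoxy}-5-(1,3-dioxolan-2-yl)-3-methoxyphenyl]acetate
Conditions: PPh3, DIAD, THF, 0 °C to rt
Reagents that add atoms: none
Why: A second Mitsunobu etherification attaches the ring B block through its phenol oxygen and completes the ring B–C–D benzyl ether chain with both arylacetates in place.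

Step 18
Reactants: 22 the bis(arylacetate) of step 17
Product: 23 bis(diazoacetate) in which both ArCH2CO2Me groups of 22 have become ArC(=N2)CO2Me
Conditions: p-ABSA (3 equiv), DBU (3.5 equiv), MeCN, 0 °C to rt
Reagents that add atoms: 4-acetamidobenzenesulfonyl azide, CC(=O)Nc1ccc(cc1)S(=O)(=O)N=[N+]=[N-]
Why: Regitz diazo transfer occurs at both arylacetate methylene groups, the only DBU-acidic C–H bonds left now that unit 3 carries a silyl ether instead of an ester.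

Step 19
Reactants: 23 bis(diazoacetate)
Product: 25 trans,trans diester methyl (2S,3S)-2-[(2S,3S)-2-DE-7-methoxy-3-(methoxycarbonyl)-2,3-dihydro-1-benzofuran-5-yl]-5-(1,3-dioxolan-2-yl)-7-methoxy-2,3-dihydro-1-benzofuran-3-carboxylate, via cis,cis diester 24 (not isolated)
Conditions: Rh2(R-PTTL)4 (4 mol%), toluene (0.01 mol/L), −78 to −40 °C; then DBU, rt to 40 °C
Reagents that add atoms: none
Why: Each diazo ester loses dinitrogen at the dirhodium catalyst to give an electrophilic donor–acceptor carbene, which inserts into the adjacent ArO–CH2–Ar C–H bond in one asynchronous event where hydride-like transfer to the carbene carbon and C–C bond formation take place within a C–H–C triangle. The closest known reaction is the enantioselective intramolecular C–H insertion of 2-benzyloxyphenyl diazoacetates to cis-2-aryl-2,3-dihydrobenzofuran-3-carboxylates under chiral dirhodium tetracarboxylates, here run at two sites of one substrate. Both rings close in the 1,5 insertion mode, the new C2–C3 bond completing a five-membered oxygen ring on ring B (unit 1) and on ring C (unit 2). C2 of both rings is set by the catalyst, which selects one of the two diastereotopic benzylic hydrogens (the R catalyst for 2S, mirror to step 11), whereas C3 is formed cis and is then equilibrated by DBU through its ester enolate to the thermodynamically preferred 2,3-trans arrangement. The step needs site selectivity, chemoselectivity over bimolecular carbene reactions and catalyst control in the presence of unit 3; these are secured because each carbene has exactly one C–H bond in a 1,5 relation, that bond is activated by the ether oxygen and an electron-rich arene, unit 3 carries no hydroxyl or enolisable group and its stereocentres lie far from both reacting sites, and the reaction is run dilute and cold.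

Step 20
Reactants: 25 trans,trans diester
Product: 27 (2S,3R)-2-[(2S,3R)-2-DE-3-(hydroxymethyl)-7-methoxy-2,3-dihydro-1-benzofuran-5-yl]-3-(hydroxymethyl)-7-methoxy-2,3-dihydro-1-benzofuran-5-carbaldehyde, via diol acetal 26 (not isolated)
Conditions: LiAlH4, THF, 0 °C; then aq HCl (1 mol/L), THF, rt
Reagents that add atoms: water, O
Why: Hydride reduction converts both esters into primary alcohols, which fixes the trans configuration by removing the enolisable C3–H, and the acidic work-up then hydrolyses the ring B dioxolane without affecting the triisopropylsilyl ethers.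

Step 21
Reactants: 27 the diol aldehyde of step 20
Product: 28 BCDE-carbaldehyde (bis-TBS ether of 27)
Conditions: TBSCl, imidazole, DMF, rt
Reagents that add atoms: tert-butyldimethylsilyl chloride, CC(C)(C)[Si](C)(C)Cl
Why: Silylation of the two primary alcohols removes all acidic protons before the enolate addition and leaves the aldehyde unchanged.

Step 22
Reactants: 29 3-(4-hydroxy-3-methoxyphenyl)propanoic acid
Product: 31 3-ArSi-propanoic acid, via bis-silyl compound 30 (not isolated)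
Conditions: TIPSCl (2.3 equiv), imidazole, DMF, rt; then K2CO3, MeOH/H2O, rt; aq HCl to pH 3
Reagents that add atoms: triisopropylsilyl chloride, CC(C)[Si](Cl)(C(C)C)C(C)C
Why: Silylation of both the phenol and the acid is followed by selective basic hydrolysis of the far more labile silyl ester, which leaves the aryl silyl ether in place.

Step 23
Reactants: 31 3-ArSi-propanoic acid; 32 (R)-4-benzyl-1,3-oxazolidin-2-one
Product: 34 (R)-4-benzyl-3-(3-ArSi-propanoyl)-1,3-oxazolidin-2-one, via mixed pivalic anhydride 33 (not isolated)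
Conditions: PivCl, Et3N, THF, −20 °C; then 32, LiCl, rt
Reagents that add atoms: none
Why: N-Acylation of the Evans oxazolidinone through the mixed pivalic anhydride under LiCl and Et3N installs the chiral auxiliary without a strong base.

Step 24
Reactants: 34 (R)-4-benzyl-3-(3-ArSi-propanoyl)-1,3-oxazolidin-2-one
Product: 36 tert-butyl (3S)-3-(ArSi-methyl)-4-[(4R)-4-benzyl-2-oxo-1,3-oxazolidin-3-yl]-4-oxobutanoate, via sodium enolate 35 (not isolated)
Conditions: NaN(SiMe3)2, THF, −78 °C; then BrCH2CO2t-Bu, −78 to −40 °C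
Reagents that add atoms: tert-butyl bromoacetate, CC(C)(C)OC(=O)CBr
Why: In this Evans asymmetric alkylation the chelated Z sodium enolate is attacked by the bromoacetate on the face opposite the auxiliary benzyl group, which sets the S stereocentre that becomes C4 of the tetrahydrofuran.

Step 25
Reactants: 36 the alkylated imide of step 24
Product: 38 (4S)-4-(ArSi-methyl)oxolan-2-one, via hydroxy ester 37 (not isolated)
Conditions: LiBH4, MeOH (1 equiv), THF, 0 °C; then TFA, CH2Cl2, rt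
Reagents that add atoms: none
Why: Borohydride cleaves the imide reductively to the primary alcohol and frees the auxiliary without touching the tert-butyl ester, and acid then closes the γ-lactone with loss of isobutene while the stereocentre is unaffected.

Step 26
Reactants: 38 (4S)-4-(ArSi-methyl)oxolan-2-one; 28 BCDE-carbaldehyde
Product: 40 (3R,4S)-3-[BCDE(hydroxy)methyl]-4-(ArSi-methyl)oxolan-2-one (both carbinol epimers), via lithium enolate 39 (not isolated)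
Conditions: LiN(SiMe3)2, THF, −78 °C; then 28, −78 °C; AcOH
Reagents that add atoms: none
Why: Aldol addition of the lactone lithium enolate to the aldehyde takes place on the enolate face opposite the 4-benzyl group and so sets C3 trans to C4, while the carbinol carbon is formed as a mixture that the later cation closure makes irrelevant.

Step 27
Reactants: 40 the aldol adduct of step 26
Product: 41 (2S,3S)-2-[BCDE(hydroxy)methyl]-3-(ArSi-methyl)butane-1,4-diol (both carbinol epimers)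
Conditions: LiAlH4, THF, 0 °C
Reagents that add atoms: none
Why: Hydride reduction opens the lactone to the 1,4-diol without affecting the existing stereocentres or the silyl ethers.

Step 28
Reactants: 41 the triol of step 27
Product: 42 [(2R,3S,4S)-2-BCDE-4-(ArSi-methyl)oxolan-3-yl]methanol
Conditions: CSA (0.1 equiv), CH2Cl2, 0 °C
Reagents that add atoms: none
Why: Acid ionises the para-alkoxy-activated secondary benzylic alcohol and the primary hydroxyl on the benzyl-bearing carbon captures the cation in a 5-exo closure with the aryl group settling trans to the C3 hydroxymethyl group (2R), so both carbinol epimers converge, the 3,4-cis relationship inherited from the trans lactone is kept, and catalytic acid at 0 °C should be too mild to ionise the dihydrobenzofuran ethers.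

Step 29
Reactants: 42 the silyl-protected tetrahydrofuran of step 28
Product: 43 CNP0267891.2
Conditions: TBAF, AcOH, THF, 0 °C to rt
Reagents that add atoms: none
Why: Fluoride cleaves all five silyl ethers, and buffering with acetic acid avoids phenoxide-driven opening of the dihydrobenzofurans.

**Compound list**

1 | 5-bromovanillin | O=Cc1cc(Br)c(O)c(OC)c1 | starting material
2 | 4-(benzyloxy)-3-bromo-5-methoxybenzaldehyde | O=Cc1cc(Br)c(OCc2ccccc2)c(OC)c1 | intermediate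
3 | 2-[4-(benzyloxy)-3-bromo-5-methoxyphenyl]-1,3-dioxolane | COc1cc(cc(Br)c1OCc1ccccc1)C1OCCO1 | intermediate
4 | dimethyl malonate | COC(=O)CC(=O)OC | starting material
5 | dimethyl 2-[2-(benzyloxy)-5-(1,3-dioxolan-2-yl)-3-methoxyphenyl]malonate | COC(=O)C(C(=O)OC)c1cc(cc(OC)c1OCc1ccccc1)C1OCCO1 | intermediate
6 | methyl 2-[2-(benzyloxy)-5-(1,3-dioxolan-2-yl)-3-methoxyphenyl]acetate | COC(=O)Cc1cc(cc(OC)c1OCc1ccccc1)C1OCCO1 | intermediate
7 | methyl 2-[5-(1,3-dioxolan-2-yl)-2-hydroxy-3-methoxyphenyl]acetate | COC(=O)Cc1cc(cc(OC)c1O)C1OCCO1 | intermediate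
8 | methyl 2-(5-formyl-2-hydroxy-3-methoxyphenyl)acetate | COC(=O)Cc1cc(C=O)cc(OC)c1O | intermediate
9 | vanillin | COc1cc(C=O)ccc1O | starting material
10 | 3-methoxy-4-(triisopropylsilyloxy)benzaldehyde | COc1cc(C=O)ccc1O[Si](C(C)C)(C(C)C)C(C)C | intermediate
11 | [3-methoxy-4-(triisopropylsilyloxy)phenyl]methanol | COc1cc(CO)ccc1O[Si](C(C)C)(C(C)C)C(C)C | intermediate
12 | methyl 2-[2-(ArSi-methoxy)-5-(1,3-dioxolan-2-yl)-3-methoxyphenyl]acetate | COC(=O)Cc1cc(cc(OC)c1OCc1ccc(O[Si](C(C)C)(C(C)C)C(C)C)c(OC)c1)C1OCCO1 | intermediate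
13 | methyl 2-[2-(ArSi-methoxy)-5-(1,3-dioxolan-2-yl)-3-methoxyphenyl]-2-diazoacetate | COC(=O)C(=[N+]=[N-])c1cc(cc(OC)c1OCc1ccc(O[Si](C(C)C)(C(C)C)C(C)C)c(OC)c1)C1OCCO1 | intermediate
14 | cis ester, methyl (2R,3S)-2-ArSi-5-(1,3-dioxolan-2-yl)-7-methoxy-2,3-dihydro-1-benzofuran-3-carboxylate | O1CCOC1c1cc(OC)c2c(c1)[C@H](C(=O)OC)[C@H](c1ccc(O[Si](C(C)C)(C(C)C)C(C)C)c(OC)c1)O2 | intermediate
15 | trans ester, methyl (2R,3R)-2-ArSi-5-(1,3-dioxolan-2-yl)-7-methoxy-2,3-dihydro-1-benzofuran-3-carboxylate | O1CCOC1c1cc(OC)c2c(c1)[C@@H](C(=O)OC)[C@H](c1ccc(O[Si](C(C)C)(C(C)C)C(C)C)c(OC)c1)O2 | intermediate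
16 | acetal alcohol, [(2R,3S)-2-ArSi-5-(1,3-dioxolan-2-yl)-7-methoxy-2,3-dihydro-1-benzofuran-3-yl]methanol | O1CCOC1c1cc(OC)c2c(c1)[C@@H](CO)[C@H](c1ccc(O[Si](C(C)C)(C(C)C)C(C)C)c(OC)c1)O2 | intermediate
17 | (2R,3S)-2-ArSi-3-(hydroxymethyl)-7-methoxy-2,3-dihydro-1-benzofuran-5-carbaldehyde | O=Cc1cc(OC)c2c(c1)[C@@H](CO)[C@H](c1ccc(O[Si](C(C)C)(C(C)C)C(C)C)c(OC)c1)O2 | intermediate
18 | (2R,3S)-2-ArSi-7-methoxy-3-[(triisopropylsilyloxy)methyl]-2,3-dihydro-1-benzofuran-5-carbaldehyde | O=Cc1cc(OC)c2c(c1)[C@@H](CO[Si](C(C)C)(C(C)C)C(C)C)[C@H](c1ccc(O[Si](C(C)C)(C(C)C)C(C)C)c(OC)c1)O2 | intermediate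
19 | DE-methanol | OCc1cc(OC)c2c(c1)[C@@H](CO[Si](C(C)C)(C(C)C)C(C)C)[C@H](c1ccc(O[Si](C(C)C)(C(C)C)C(C)C)c(OC)c1)O2 | intermediate
20 | methyl 2-[2-(DE-methoxy)-5-formyl-3-methoxyphenyl]acetate | COC(=O)Cc1cc(C=O)cc(OC)c1OCc1cc(OC)c2c(c1)[C@@H](CO[Si](C(C)C)(C(C)C)C(C)C)[C@H](c1ccc(O[Si](C(C)C)(C(C)C)C(C)C)c(OC)c1)O2 | intermediate
21 | methyl 2-[2-(DE-methoxy)-5-(hydroxymethyl)-3-methoxyphenyl]acetate | COC(=O)Cc1cc(CO)cc(OC)c1OCc1cc(OC)c2c(c1)[C@@H](CO[Si](C(C)C)(C(C)C)C(C)C)[C@H](c1ccc(O[Si](C(C)C)(C(C)C)C(C)C)c(OC)c1)O2 | intermediate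
22 | bis(arylacetate), methyl 2-[2-{[4-(DE-methoxy)-3-methoxy-5-(2-methoxy-2-oxoethyl)phenyl]methoxy}-5-(1,3-dioxolan-2-yl)-3-methoxyphenyl]acetate | COC(=O)Cc1cc(cc(OC)c1OCc1cc(OC)c(OCc2cc(OC)c3c(c2)[C@@H](CO[Si](C(C)C)(C(C)C)C(C)C)[C@H](c2ccc(O[Si](C(C)C)(C(C)C)C(C)C)c(OC)c2)O3)c(CC(=O)OC)c1)C1OCCO1 | intermediate
23 | bis(diazoacetate) of 22 (both ArCH2CO2Me as ArC(=N2)CO2Me) | COC(=O)C(=[N+]=[N-])c1cc(cc(OC)c1OCc1cc(OC)c(OCc2cc(OC)c3c(c2)[C@@H](CO[Si](C(C)C)(C(C)C)C(C)C)[C@H](c2ccc(O[Si](C(C)C)(C(C)C)C(C)C)c(OC)c2)O3)c(c1)C(=[N+]=[N-])C(=O)OC)C1OCCO1 | intermediate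
24 | cis,cis diester, the (2S,3R),(2S,3R) C3 epimer of 25 at units 1 and 2 | O1CCOC1c1cc(OC)c2c(c1)[C@@H](C(=O)OC)[C@@H](c1cc(OC)c3c(c1)[C@@H](C(=O)OC)[C@@H](c1cc(OC)c4c(c1)[C@@H](CO[Si](C(C)C)(C(C)C)C(C)C)[C@H](c1ccc(O[Si](C(C)C)(C(C)C)C(C)C)c(OC)c1)O4)O3)O2 | intermediate
25 | trans,trans diester, methyl (2S,3S)-2-[(2S,3S)-2-DE-7-methoxy-3-(methoxycarbonyl)-2,3-dihydro-1-benzofuran-5-yl]-5-(1,3-dioxolan-2-yl)-7-methoxy-2,3-dihydro-1-benzofuran-3-carboxylate | O1CCOC1c1cc(OC)c2c(c1)[C@H](C(=O)OC)[C@@H](c1cc(OC)c3c(c1)[C@H](C(=O)OC)[C@@H](c1cc(OC)c4c(c1)[C@@H](CO[Si](C(C)C)(C(C)C)C(C)C)[C@H](c1ccc(O[Si](C(C)C)(C(C)C)C(C)C)c(OC)c1)O4)O3)O2 | intermediate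
26 | diol acetal, 25 with both CO2Me reduced to CH2OH (units 1 and 2 now 2S,3R) | O1CCOC1c1cc(OC)c2c(c1)[C@H](CO)[C@@H](c1cc(OC)c3c(c1)[C@H](CO)[C@@H](c1cc(OC)c4c(c1)[C@@H](CO[Si](C(C)C)(C(C)C)C(C)C)[C@H](c1ccc(O[Si](C(C)C)(C(C)C)C(C)C)c(OC)c1)O4)O3)O2 | intermediate
27 | (2S,3R)-2-[(2S,3R)-2-DE-3-(hydroxymethyl)-7-methoxy-2,3-dihydro-1-benzofuran-5-yl]-3-(hydroxymethyl)-7-methoxy-2,3-dihydro-1-benzofuran-5-carbaldehyde | O=Cc1cc(OC)c2c(c1)[C@H](CO)[C@@H](c1cc(OC)c3c(c1)[C@H](CO)[C@@H](c1cc(OC)c4c(c1)[C@@H](CO[Si](C(C)C)(C(C)C)C(C)C)[C@H](c1ccc(O[Si](C(C)C)(C(C)C)C(C)C)c(OC)c1)O4)O3)O2 | intermediate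
28 | BCDE-carbaldehyde (bis-TBS ether of 27) | O=Cc1cc(OC)c2c(c1)[C@H](CO[Si](C)(C)C(C)(C)C)[C@@H](c1cc(OC)c3c(c1)[C@H](CO[Si](C)(C)C(C)(C)C)[C@@H](c1cc(OC)c4c(c1)[C@@H](CO[Si](C(C)C)(C(C)C)C(C)C)[C@H](c1ccc(O[Si](C(C)C)(C(C)C)C(C)C)c(OC)c1)O4)O3)O2 | intermediate
29 | 3-(4-hydroxy-3-methoxyphenyl)propanoic acid | COc1cc(CCC(O)=O)ccc1O | starting material
30 | triisopropylsilyl 3-ArSi-propanoate | COc1cc(CCC(=O)O[Si](C(C)C)(C(C)C)C(C)C)ccc1O[Si](C(C)C)(C(C)C)C(C)C | intermediate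
31 | 3-ArSi-propanoic acid | COc1cc(CCC(O)=O)ccc1O[Si](C(C)C)(C(C)C)C(C)C | intermediate
32 | (R)-4-benzyl-1,3-oxazolidin-2-one | O=C1N[C@H](Cc2ccccc2)CO1 | starting material
33 | mixed anhydride of 31 with pivalic acid | COc1cc(CCC(=O)OC(=O)C(C)(C)C)ccc1O[Si](C(C)C)(C(C)C)C(C)C | intermediate
34 | (R)-4-benzyl-3-(3-ArSi-propanoyl)-1,3-oxazolidin-2-one | COc1cc(CCC(=O)N2[C@H](Cc3ccccc3)COC2=O)ccc1O[Si](C(C)C)(C(C)C)C(C)C | intermediate
35 | sodium Z-enolate of 34 | [Na+].COc1cc(C/C=C(\[O-])N2[C@H](Cc3ccccc3)COC2=O)ccc1O[Si](C(C)C)(C(C)C)C(C)C | intermediate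
36 | tert-butyl (3S)-3-(ArSi-methyl)-4-[(4R)-4-benzyl-2-oxo-1,3-oxazolidin-3-yl]-4-oxobutanoate | COc1cc(C[C@@H](CC(=O)OC(C)(C)C)C(=O)N2[C@H](Cc3ccccc3)COC2=O)ccc1O[Si](C(C)C)(C(C)C)C(C)C | intermediate
37 | tert-butyl (3S)-3-(ArSi-methyl)-4-hydroxybutanoate | COc1cc(C[C@@H](CC(=O)OC(C)(C)C)CO)ccc1O[Si](C(C)C)(C(C)C)C(C)C | intermediate
38 | (4S)-4-(ArSi-methyl)oxolan-2-one | COc1cc(C[C@H]2CC(=O)OC2)ccc1O[Si](C(C)C)(C(C)C)C(C)C | intermediate
39 | lithium enolate of 38 | [Li+].COc1cc(C[C@H]2C=C([O-])OC2)ccc1O[Si](C(C)C)(C(C)C)C(C)C | intermediate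
40 | (3R,4S)-3-[BCDE(hydroxy)methyl]-4-(ArSi-methyl)oxolan-2-one, both carbinol epimers | COc1cc(C[C@@H]2COC(=O)[C@H]2C(O)c2cc(OC)c3c(c2)[C@H](CO[Si](C)(C)C(C)(C)C)[C@@H](c2cc(OC)c4c(c2)[C@H](CO[Si](C)(C)C(C)(C)C)[C@@H](c2cc(OC)c5c(c2)[C@@H](CO[Si](C(C)C)(C(C)C)C(C)C)[C@H](c2ccc(O[Si](C(C)C)(C(C)C)C(C)C)c(OC)c2)O5)O4)O3)ccc1O[Si](C(C)C)(C(C)C)C(C)C | intermediate
41 | (2S,3S)-2-[BCDE(hydroxy)methyl]-3-(ArSi-methyl)butane-1,4-diol, both carbinol epimers | COc1cc(C[C@H](CO)[C@@H](CO)C(O)c2cc(OC)c3c(c2)[C@H](CO[Si](C)(C)C(C)(C)C)[C@@H](c2cc(OC)c4c(c2)[C@H](CO[Si](C)(C)C(C)(C)C)[C@@H](c2cc(OC)c5c(c2)[C@@H](CO[Si](C(C)C)(C(C)C)C(C)C)[C@H](c2ccc(O[Si](C(C)C)(C(C)C)C(C)C)c(OC)c2)O5)O4)O3)ccc1O[Si](C(C)C)(C(C)C)C(C)C | intermediate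
42 | [(2R,3S,4S)-2-BCDE-4-(ArSi-methyl)oxolan-3-yl]methanol | COc1cc(C[C@@H]2CO[C@@H](c3cc(OC)c4c(c3)[C@H](CO[Si](C)(C)C(C)(C)C)[C@@H](c3cc(OC)c5c(c3)[C@H](CO[Si](C)(C)C(C)(C)C)[C@@H](c3cc(OC)c6c(c3)[C@@H](CO[Si](C(C)C)(C(C)C)C(C)C)[C@H](c3ccc(O[Si](C(C)C)(C(C)C)C(C)C)c(OC)c3)O6)O5)O4)[C@@H]2CO)ccc1O[Si](C(C)C)(C(C)C)C(C)C | intermediate
43 | CNP0267891.2 | COc1cc(C[C@@H]2CO[C@@H](c3cc(OC)c4c(c3)[C@H](CO)[C@@H](c3cc(OC)c5c(c3)[C@H](CO)[C@@H](c3cc(OC)c6c(c3)[C@@H](CO)[C@H](c3ccc(O)c(OC)c3)O6)O5)O4)[C@@H]2CO)ccc1O | target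

**Step count and risks**

Total: 29 steps. Longest linear sequence: 22 steps from 5-bromovanillin (steps 1–5, 9–21, 26–29).

Steps most likely to fail:

1. Step 19. The second insertion may be slow or poorly controlled by the catalyst once the first ring has formed, or the two carbene termini may react bimolecularly at the concentration needed. The fallback forms the two rings one at a time, repeating the proven cycle of steps 9–14; it sets out from 19 and returns at 28.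
   - Mitsunobu coupling of 19 with 7 should give ether F1, and diazo transfer should give diazo ester F2.
   - Rh2(R-PTTL)4 should give cis ester F3, which DBU equilibrates to trans ester F4.
   - LiAlH4 should give acetal alcohol F5, and the acidic work-up hydroxy aldehyde F6.
   - TBSCl should give silyl ether F7, and NaBH4 benzylic alcohol F8.
   - A second Mitsunobu coupling with 7 should give ether F9, and diazo transfer diazo ester F10.
   - Rh2(R-PTTL)4 should give cis ester F11, and DBU trans ester F12.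
   - LiAlH4 should give acetal alcohol F13, and the acidic work-up hydroxy aldehyde F14.
   - Silylation of F14 with TBSCl gives 28.

2. Step 17. The redox condensation may stall at the doubly ortho-substituted phenol, or the para-alkoxybenzyl oxyphosphonium may ionise and alkylate carbon. The fallback sets out from 21 and returns at 22: Appel bromination (CBr4, PPh3, CH2Cl2, 0 °C) should give benzylic bromide F15, used crude, and Williamson alkylation of phenol 7 with it (K2CO3, acetone, rt) gives 22.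

3. Step 26. The aldol addition to the hindered, electron-rich aldehyde may be incomplete or revert on warming. The fallback makes the same C–C bond by acylation instead of addition; it sets out from 28 and returns at 40.
   - Pinnick oxidation (NaClO2, NaH2PO4, 2-methyl-2-butene, t-BuOH/H2O) should give carboxylic acid F16.
   - Carbonyldiimidazole should convert it into acyl imidazolide F17.
   - Acylation of lithium enolate 39 (2.2 equiv, THF, −78 °C) should give trans keto lactone F18.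
   - NaBH4 (MeOH/THF, −20 °C) reduces the ketone to the carbinol mixture 40.

Further compounds
F1 | step 19 | methyl 2-[2-(DE-methoxy)-5-(1,3-dioxolan-2-yl)-3-methoxyphenyl]acetate | COC(=O)Cc1cc(cc(OC)c1OCc1cc(OC)c2c(c1)[C@@H](CO[Si](C(C)C)(C(C)C)C(C)C)[C@H](c1ccc(O[Si](C(C)C)(C(C)C)C(C)C)c(OC)c1)O2)C1OCCO1
F2 | step 19 | methyl 2-[2-(DE-methoxy)-5-(1,3-dioxolan-2-yl)-3-methoxyphenyl]-2-diazoacetate | COC(=O)C(=[N+]=[N-])c1cc(cc(OC)c1OCc1cc(OC)c2c(c1)[C@@H](CO[Si](C(C)C)(C(C)C)C(C)C)[C@H](c1ccc(O[Si](C(C)C)(C(C)C)C(C)C)c(OC)c1)O2)C1OCCO1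
F3 | step 19 | methyl (2S,3R)-2-DE-5-(1,3-dioxolan-2-yl)-7-methoxy-2,3-dihydro-1-benzofuran-3-carboxylate (cis) | O1CCOC1c1cc(OC)c2c(c1)[C@@H](C(=O)OC)[C@@H](c1cc(OC)c3c(c1)[C@@H](CO[Si](C(C)C)(C(C)C)C(C)C)[C@H](c1ccc(O[Si](C(C)C)(C(C)C)C(C)C)c(OC)c1)O3)O2
F4 | step 19 | methyl (2S,3S)-2-DE-5-(1,3-dioxolan-2-yl)-7-methoxy-2,3-dihydro-1-benzofuran-3-carboxylate (trans) | O1CCOC1c1cc(OC)c2c(c1)[C@H](C(=O)OC)[C@@H](c1cc(OC)c3c(c1)[C@@H](CO[Si](C(C)C)(C(C)C)C(C)C)[C@H](c1ccc(O[Si](C(C)C)(C(C)C)C(C)C)c(OC)c1)O3)O2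
F5 | step 19 | [(2S,3R)-2-DE-5-(1,3-dioxolan-2-yl)-7-methoxy-2,3-dihydro-1-benzofuran-3-yl]methanol | O1CCOC1c1cc(OC)c2c(c1)[C@H](CO)[C@@H](c1cc(OC)c3c(c1)[C@@H](CO[Si](C(C)C)(C(C)C)C(C)C)[C@H](c1ccc(O[Si](C(C)C)(C(C)C)C(C)C)c(OC)c1)O3)O2
F6 | step 19 | (2S,3R)-2-DE-3-(hydroxymethyl)-7-methoxy-2,3-dihydro-1-benzofuran-5-carbaldehyde | O=Cc1cc(OC)c2c(c1)[C@H](CO)[C@@H](c1cc(OC)c3c(c1)[C@@H](CO[Si](C(C)C)(C(C)C)C(C)C)[C@H](c1ccc(O[Si](C(C)C)(C(C)C)C(C)C)c(OC)c1)O3)O2
F7 | step 19 | (2S,3R)-3-[(tert-butyldimethylsilyloxy)methyl]-2-DE-7-methoxy-2,3-dihydro-1-benzofuran-5-carbaldehyde | O=Cc1cc(OC)c2c(c1)[C@H](CO[Si](C)(C)C(C)(C)C)[C@@H](c1cc(OC)c3c(c1)[C@@H](CO[Si](C(C)C)(C(C)C)C(C)C)[C@H](c1ccc(O[Si](C(C)C)(C(C)C)C(C)C)c(OC)c1)O3)O2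
F8 | step 19 | {(2S,3R)-3-[(tert-butyldimethylsilyloxy)methyl]-2-DE-7-methoxy-2,3-dihydro-1-benzofuran-5-yl}methanol | OCc1cc(OC)c2c(c1)[C@H](CO[Si](C)(C)C(C)(C)C)[C@@H](c1cc(OC)c3c(c1)[C@@H](CO[Si](C(C)C)(C(C)C)C(C)C)[C@H](c1ccc(O[Si](C(C)C)(C(C)C)C(C)C)c(OC)c1)O3)O2
F9 | step 19 | methyl 2-[5-(1,3-dioxolan-2-yl)-3-methoxy-2-(aryl-methoxy)phenyl]acetate, aryl = the 5-yl group of F8 | COC(=O)Cc1cc(cc(OC)c1OCc1cc(OC)c2c(c1)[C@H](CO[Si](C)(C)C(C)(C)C)[C@@H](c1cc(OC)c3c(c1)[C@@H](CO[Si](C(C)C)(C(C)C)C(C)C)[C@H](c1ccc(O[Si](C(C)C)(C(C)C)C(C)C)c(OC)c1)O3)O2)C1OCCO1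
F10 | step 19 | diazoacetate of F9 | COC(=O)C(=[N+]=[N-])c1cc(cc(OC)c1OCc1cc(OC)c2c(c1)[C@H](CO[Si](C)(C)C(C)(C)C)[C@@H](c1cc(OC)c3c(c1)[C@@H](CO[Si](C(C)C)(C(C)C)C(C)C)[C@H](c1ccc(O[Si](C(C)C)(C(C)C)C(C)C)c(OC)c1)O3)O2)C1OCCO1
F11 | step 19 | cis ester at unit 1, the (2S,3R) C3 epimer of F12 | O1CCOC1c1cc(OC)c2c(c1)[C@@H](C(=O)OC)[C@@H](c1cc(OC)c3c(c1)[C@H](CO[Si](C)(C)C(C)(C)C)[C@@H](c1cc(OC)c4c(c1)[C@@H](CO[Si](C(C)C)(C(C)C)C(C)C)[C@H](c1ccc(O[Si](C(C)C)(C(C)C)C(C)C)c(OC)c1)O4)O3)O2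
F12 | step 19 | methyl (2S,3S)-2-{(2S,3R)-3-[(tert-butyldimethylsilyloxy)methyl]-2-DE-7-methoxy-2,3-dihydro-1-benzofuran-5-yl}-5-(1,3-dioxolan-2-yl)-7-methoxy-2,3-dihydro-1-benzofuran-3-carboxylate (trans) | O1CCOC1c1cc(OC)c2c(c1)[C@H](C(=O)OC)[C@@H](c1cc(OC)c3c(c1)[C@H](CO[Si](C)(C)C(C)(C)C)[C@@H](c1cc(OC)c4c(c1)[C@@H](CO[Si](C(C)C)(C(C)C)C(C)C)[C@H](c1ccc(O[Si](C(C)C)(C(C)C)C(C)C)c(OC)c1)O4)O3)O2
F13 | step 19 | acetal alcohol, F12 with CO2Me reduced to CH2OH | O1CCOC1c1cc(OC)c2c(c1)[C@H](CO)[C@@H](c1cc(OC)c3c(c1)[C@H](CO[Si](C)(C)C(C)(C)C)[C@@H](c1cc(OC)c4c(c1)[C@@H](CO[Si](C(C)C)(C(C)C)C(C)C)[C@H](c1ccc(O[Si](C(C)C)(C(C)C)C(C)C)c(OC)c1)O4)O3)O2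
F14 | step 19 | hydroxy aldehyde, 28 with the unit 1 silyl ether as free CH2OH | O=Cc1cc(OC)c2c(c1)[C@H](CO)[C@@H](c1cc(OC)c3c(c1)[C@H](CO[Si](C)(C)C(C)(C)C)[C@@H](c1cc(OC)c4c(c1)[C@@H](CO[Si](C(C)C)(C(C)C)C(C)C)[C@H](c1ccc(O[Si](C(C)C)(C(C)C)C(C)C)c(OC)c1)O4)O3)O2
F15 | step 17 | methyl 2-[5-(bromomethyl)-2-(DE-methoxy)-3-methoxyphenyl]acetate | COC(=O)Cc1cc(CBr)cc(OC)c1OCc1cc(OC)c2c(c1)[C@@H](CO[Si](C(C)C)(C(C)C)C(C)C)[C@H](c1ccc(O[Si](C(C)C)(C(C)C)C(C)C)c(OC)c1)O2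
F16 | step 26 | BCDE-carboxylic acid | OC(=O)c1cc(OC)c2c(c1)[C@H](CO[Si](C)(C)C(C)(C)C)[C@@H](c1cc(OC)c3c(c1)[C@H](CO[Si](C)(C)C(C)(C)C)[C@@H](c1cc(OC)c4c(c1)[C@@H](CO[Si](C(C)C)(C(C)C)C(C)C)[C@H](c1ccc(O[Si](C(C)C)(C(C)C)C(C)C)c(OC)c1)O4)O3)O2
F17 | step 26 | BCDE-carbonyl imidazolide (1-acylimidazole of F16) | O=C(n1ccnc1)c1cc(OC)c2c(c1)[C@H](CO[Si](C)(C)C(C)(C)C)[C@@H](c1cc(OC)c3c(c1)[C@H](CO[Si](C)(C)C(C)(C)C)[C@@H](c1cc(OC)c4c(c1)[C@@H](CO[Si](C(C)C)(C(C)C)C(C)C)[C@H](c1ccc(O[Si](C(C)C)(C(C)C)C(C)C)c(OC)c1)O4)O3)O2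
F18 | step 26 | (3R,4S)-3-(BCDE-carbonyl)-4-(ArSi-methyl)oxolan-2-one (trans keto lactone) | COc1cc(C[C@@H]2COC(=O)[C@H]2C(=O)c2cc(OC)c3c(c2)[C@H](CO[Si](C)(C)C(C)(C)C)[C@@H](c2cc(OC)c4c(c2)[C@H](CO[Si](C)(C)C(C)(C)C)[C@@H](c2cc(OC)c5c(c2)[C@@H](CO[Si](C(C)C)(C(C)C)C(C)C)[C@H](c2ccc(O[Si](C(C)C)(C(C)C)C(C)C)c(OC)c2)O5)O4)O3)ccc1O[Si](C(C)C)(C(C)C)C(C)C
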